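Everything rests on cutting the bond between the vinylic CH (C2) and the carbinol carbon (C3) of the Z-configured γ-acetoxy enoate C1(CO2Me)=C2H–C3H(OAc) that sits in the 14-membered carbocycle. A catalytic asymmetric Nozaki–Hiyama–Kishi macrocyclisation makes this bond. In one operation it closes the ring, sets (R)-C3 under ligand control, and carries over the Z-geometry of C1=C2. It also caps O3 as a silyl ether through its own turnover reagent, so the cis ester cannot close a butenolide. The precursor is an open chain with a C3 aldehyde at one end and a (Z)-β-triflyloxy acrylate (C2) at the other. It already holds the C5–C8 diene, (R)-C10 and the C11=C12 enoate.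

Key step: step 12

Numbering: the ring atoms run C1 (C–CO2Me), C2 (=CH), C3 (CHOAc), C4 (CH2), C5 (C–CH3), C6 (=CH), C7 (=CH), C8 (C–iPr), C9 (CH2), C10 (CHOH), C11 (C–CO2Me), C12 (=CH), C13 (CH2), C14 (CH2, bonded to C1). Open-chain precursors keep these numbers. The target is (1Z,3R,5E,7E,10R,11Z).

Assumption: the catalyst antipode named in step 12 is taken to direct attack to the Si face of the aldehyde. If it proves opposite, its mirror image is used. In step 5 the catalyst enantiomer is chosen to direct attack to the Si face. All starting materials are catalogue compounds.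

Step 1
Reactants: 1 tert-butyl(but-3-yn-1-yloxy)dimethylsilane
Product: 2 (E)-tert-butyl[(4-iodo-3-methylbut-3-en-1-yl)oxy]dimethylsilane (C3–C6 piece)
Conditions: Me3Al (2 equiv), Cp2ZrCl2 (0.2 equiv), CH2Cl2, 0 °C to rt; then I2, THF, −30 °C
Reagents that add atoms: trimethylaluminium C[Al](C)C; iodine II
Why: The zirconium-catalysed Negishi carboalumination adds methyl and aluminium syn with the metal on the terminal carbon, and iodinolysis with retention gives the E-iodide.

Step 2
Reactants: 3 3-methylbut-1-yne
Product: 5 (Z)-2-(2-bromo-3-methylbut-1-en-1-yl)-4,4,5,5-tetramethyl-1,3,2-dioxaborolane, via alkenyldibromoborane 4 (not isolated)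
Conditions: BBr3, CH2Cl2, −78 °C to rt; then pinacol, −78 °C to rt
Reagents that add atoms: boron tribromide BrB(Br)Br; pinacol CC(C)(O)C(C)(C)O
Why: Haloboration adds Br and B syn across the terminal alkyne with boron on the CH terminus (C7), and esterification with pinacol freezes the geometry with Br cis to B.

Step 3
Reactants: 5 (Z)-bromoalkenyl pinacolboronate; 6 (2-tert-butoxy-2-oxoethyl)zinc chloride
Product: 7 tert-butyl (3E)-4-methyl-3-[(4,4,5,5-tetramethyl-1,3,2-dioxaborolan-2-yl)methylidene]pentanoate (C9H2 cis to boron, isopropyl trans)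
Conditions: Pd(P(t-Bu)3)2 (3 mol%), THF/Et2O, rt
Reagents that add atoms: none
Why: The Negishi coupling of the Reformatsky-type zinc reagent takes place at the C–Br bond with retention and needs no base, so the boronate stays silent and C9 ends up cis to boron.

Step 4
Reactants: 7 boryl tert-butyl ester
Product: 8 (3E)-4-methyl-3-[(4,4,5,5-tetramethyl-1,3,2-dioxaborolan-2-yl)methylidene]pentanal (C10 aldehyde)
Conditions: i-Bu2AlH (1.1 equiv), CH2Cl2, −78 °C; aq. potassium sodium tartrate
Reagents that add atoms: none
Why: In this partial hydride reduction the aluminium hemiacetal of the hindered tert-butyl ester survives at −78 °C and collapses to the aldehyde only on work-up.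

Step 5
Reactants: 8 boryl aldehyde; 9 methyl propiolate
Product: 10 methyl (Z)-2-{(1R,3E)-1-hydroxy-4-methyl-3-[(4,4,5,5-tetramethyl-1,3,2-dioxaborolan-2-yl)methylidene]pentyl}-3-iodoprop-2-enoate
Conditions: TMSI (1.5 equiv), oxazaborolidinium triflimide from α,α-diphenylprolinol, o-tolylboronic acid and HNTf2 (20 mol%, the catalyst enantiomer that delivers (R)-C10), CH2Cl2, −78 °C; then 1 M HCl
Reagents that add atoms: iodotrimethylsilane C[Si](C)(C)I
Why: In this catalytic asymmetric β-iodo Morita–Baylis–Hillman (iodo-aldol) reaction TMSI adds to the propiolate to give a β-iodo allenolate that attacks the Si face of the aldehyde bound to the chiral oxazaborolidinium ion, which sets (R)-C10 and gives the Z-iodide with I cis to CO2Me.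

Step 6
Reactants: 10 β-iodo hydroxy ester
Product: 11 C10 tert-butyldimethylsilyl ether of 10
Conditions: TBSOTf, 2,6-lutidine, CH2Cl2, −78 to 0 °C
Reagents that add atoms: tert-butyldimethylsilyl triflate CC(C)(C)[Si](C)(C)OS(=O)(=O)C(F)(F)F
Why: Silylation with the reactive silyl triflate covers the hindered allylic hydroxyl without touching C10, the iodide or the boronate.

Step 7
Reactants: 11 silylated β-iodo enoate; 12 methyl 4-iodobutanoate
Product: 14 dimethyl (2Z)-2-{(1R,3E)-1-(tert-butyldimethylsilyloxy)-4-methyl-3-[(4,4,5,5-tetramethyl-1,3,2-dioxaborolan-2-yl)methylidene]pentyl}hept-2-enedioate, via alkylzinc iodide 13 (not isolated)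
Conditions: 12, Zn dust, LiCl, THF, 40 °C; then 11, PdCl2(dppf) (3 mol%), THF, rt
Reagents that add atoms: none
Why: LiCl-assisted zinc insertion followed by an sp3–sp2 Negishi coupling replaces the activated vinylic iodide with retention (C13 cis to CO2Me), and the base-free medium leaves the boronate untouched.

Step 8
Reactants: 14 boryl diester; 2 (E)-alkenyl iodide
Product: 15 dimethyl (2Z)-2-[(1R,3E,5E)-1,8-bis(tert-butyldimethylsilyloxy)-6-methyl-3-(propan-2-yl)octa-3,5-dien-1-yl]hept-2-enedioate (open chain C3 to C1)
Conditions: PdCl2(dppf) (5 mol%), Cs2CO3 (2 equiv), THF/H2O (10:1), rt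
Reagents that add atoms: none
Why: The Suzuki–Miyaura alkenyl–alkenyl coupling proceeds with retention at both partners and forms C6–C7, which gives the diene with C4 trans to C7 and isopropyl trans to C6.

Step 9
Reactants: 15 open-chain diester
Product: 17 dimethyl (2Z,6Z)-2-[(1R,3E,5E)-1,8-bis(tert-butyldimethylsilyloxy)-6-methyl-3-(propan-2-yl)octa-3,5-dien-1-yl]-6-{[(trifluoromethylsulfonyl)oxy]methylidene}hept-2-enedioate, via lithium formyl enolate 16 (not isolated)
Conditions: LiN(i-Pr)2 (1.1 equiv), THF, −78 °C; HCO2CH2CF3; then PhNTf2 (1.5 equiv), −78 to 0 °C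
Reagents that add atoms: 2,2,2-trifluoroethyl formate O=COCC(F)(F)F; N-phenylbis(trifluoromethanesulfonimide) O=S(=O)(N(c1ccccc1)S(=O)(=O)C(F)(F)F)C(F)(F)F
Why: A crossed Claisen formylation of the kinetic enolate of the only ester that has α-hydrogens brings in C2, and O-sulfonylation of the lithium-chelated formyl enolate, whose oxygen is held cis to the ester, gives the Z-enol triflate.

Step 10
Reactants: 17 bis-silyl enol triflate
Product: 18 C3 primary alcohol (C10 silyl ether and enol triflate kept)
Conditions: camphorsulfonic acid (10 mol%), MeOH/CH2Cl2 (1:1), 0 °C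
Reagents that add atoms: none
Why: Acid-catalysed methanolysis of silyl ethers is governed by steric access, so the primary ether at C3 is cleaved well before the hindered secondary one at C10.

Step 11
Reactants: 18 primary alcohol
Product: 19 C3 aldehyde bearing the (Z)-β-triflyloxy acrylate terminus (seco compound)
Conditions: Dess–Martin periodinane, CH2Cl2, 0 °C to rt; used without storage
Reagents that add atoms: none
Why: The Dess–Martin oxidation is fast and free of base, so the C5=C6 double bond does not move into conjugation with the new aldehyde.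

Step 12
Reactants: 19 seco aldehyde enol triflate
Product: 20 dimethyl (1Z,3R,5E,7E,10R,11Z)-10-(tert-butyldimethylsilyloxy)-5-methyl-8-(propan-2-yl)-3-(triethylsilyloxy)cyclotetradeca-1,5,7,11-tetraene-1,11-dicarboxylate
Conditions: CrCl2 (20 mol%), N-[2-((S)-4-isopropyl-4,5-dihydrooxazol-2-yl)-6-methoxyphenyl]methanesulfonamide (22 mol%), 1,8-bis(dimethylamino)naphthalene (22 mol%), NiCl2(2,9-dimethyl-1,10-phenanthroline) (3 mol%), Mn powder (4 equiv), TESCl (3 equiv), MeCN, rt, 19 added over 12 h (final 2 mM)
Reagents that add atoms: chlorotriethylsilane CC[Si](Cl)(CC)CC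
Why: Zerovalent nickel inserts into the C2–OTf bond with retention, the alkenyl group passes to chromium, the alkenyl complex of trivalent chromium adds to the C3 aldehyde, TESCl silylates the chromium alkoxide and Mn returns chromium to the divalent state. The closest known reaction type is the catalytic asymmetric Nozaki–Hiyama–Kishi coupling of alkenyl triflates with aldehydes, which is established for macrocyclisation. The 14-membered carbocycle closes in a 14-exo-trig mode, since C2 attacks the carbonyl carbon C3 and the C=O bond stays outside the ring. The new stereocentre C3 is controlled by the oxazoline–sulfonamide ligand on chromium, which directs attack to the Si face and gives (R)-C3, while the remote (R)-C10 centre should have little say. The step needs aldehyde-over-ester chemoselectivity, which organochromium reagents have by nature, ring closure over oligomerisation, secured by slow addition at high dilution, and silylation over lactonisation, secured because silyl transfer to O3 is the turnover step itself. The Z-geometry of C1=C2 (CO2Me cis to C3) is carried over from the triflate and places C14 and C3 trans in the ring.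

Step 13
Reactants: 20 macrocyclic C3 triethylsilyl ether
Product: 21 dimethyl (1Z,3R,5E,7E,10R,11Z)-3-acetoxy-10-(tert-butyldimethylsilyloxy)-5-methyl-8-(propan-2-yl)cyclotetradeca-1,5,7,11-tetraene-1,11-dicarboxylate
Conditions: Ac2O (5 equiv), Sc(OTf)3 (2 mol%), MeCN, −20 °C
Reagents that add atoms: acetic anhydride CC(=O)OC(C)=O
Why: In this Lewis-acid-catalysed direct silyl-to-acetyl exchange the ether oxygen is acylated before silicon leaves, so no free hydroxyl or alkoxide forms that could attack the cis ester, the C3–O bond and (R)-C3 are untouched, and the triethylsilyl ether reacts far faster than the hindered silyl ether at C10.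

Step 14
Reactants: 21 macrocyclic acetate silyl ether
Product: 22 dimethyl (1Z,3R,5E,7E,10R,11Z)-3-acetoxy-10-hydroxy-5-methyl-8-(propan-2-yl)cyclotetradeca-1,5,7,11-tetraene-1,11-dicarboxylate (CNP0189703.2)
Conditions: HF·pyridine, pyridine, THF, 0 °C to rt
Reagents that add atoms: none
Why: Buffered fluoride desilylation frees the C10 hydroxyl without acyl migration, ester cleavage or isomerisation of the diene, and no stereocentre is touched.

Compound list
1 | tert-butyl(but-3-yn-1-yloxy)dimethylsilane | C#CCCO[Si](C)(C)C(C)(C)C | starting material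
2 | (E)-tert-butyl[(4-iodo-3-methylbut-3-en-1-yl)oxy]dimethylsilane | CC(C)(C)[Si](C)(C)OCC/C(C)=C/I | intermediate
3 | 3-methylbut-1-yne | CC(C)C#C | starting material
4 | (Z)-(2-bromo-3-methylbut-1-en-1-yl)dibromoborane | CC(C)/C(Br)=C/B(Br)Br | intermediate
5 | (Z)-2-(2-bromo-3-methylbut-1-en-1-yl)-4,4,5,5-tetramethyl-1,3,2-dioxaborolane | CC(C)/C(Br)=C/B1OC(C)(C)C(C)(C)O1 | intermediate
6 | (2-tert-butoxy-2-oxoethyl)zinc chloride | CC(C)(C)OC(=O)C[Zn]Cl | starting material
7 | tert-butyl (3E)-4-methyl-3-[(pinacolboryl)methylidene]pentanoate | CC(C)/C(CC(=O)OC(C)(C)C)=C/B1OC(C)(C)C(C)(C)O1 | intermediate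
8 | (3E)-4-methyl-3-[(pinacolboryl)methylidene]pentanal | CC(C)/C(CC=O)=C/B1OC(C)(C)C(C)(C)O1 | intermediate
9 | methyl propiolate | C#CC(=O)OC | starting material
10 | methyl (Z)-2-{(1R,3E)-1-hydroxy-4-methyl-3-[(pinacolboryl)methylidene]pentyl}-3-iodoprop-2-enoate | CC(C)/C(C[C@@H](O)/C(C(=O)OC)=C/I)=C/B1OC(C)(C)C(C)(C)O1 | intermediate
11 | C10 tert-butyldimethylsilyl ether of 10 | CC(C)/C(C[C@@H](O[Si](C)(C)C(C)(C)C)/C(C(=O)OC)=C/I)=C/B1OC(C)(C)C(C)(C)O1 | intermediate
12 | methyl 4-iodobutanoate | COC(=O)CCCI | starting material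
13 | (4-methoxy-4-oxobutyl)zinc iodide | COC(=O)CCC[Zn]I | intermediate
14 | dimethyl (2Z)-2-{(1R,3E)-1-(tert-butyldimethylsilyloxy)-4-methyl-3-[(pinacolboryl)methylidene]pentyl}hept-2-enedioate | CC(C)/C(C[C@@H](O[Si](C)(C)C(C)(C)C)/C(C(=O)OC)=C/CCCC(=O)OC)=C/B1OC(C)(C)C(C)(C)O1 | intermediate
15 | dimethyl (2Z)-2-[(1R,3E,5E)-1,8-bis(tert-butyldimethylsilyloxy)-6-methyl-3-(propan-2-yl)octa-3,5-dien-1-yl]hept-2-enedioate | CC(C)(C)[Si](C)(C)OCC/C(C)=C/C=C(/C(C)C)C[C@@H](O[Si](C)(C)C(C)(C)C)/C(C(=O)OC)=C/CCCC(=O)OC | intermediate
16 | lithium (Z)-enolate of the C1-formylated diester | CC(C)(C)[Si](C)(C)OCC/C(C)=C/C=C(/C(C)C)C[C@@H](O[Si](C)(C)C(C)(C)C)/C(C(=O)OC)=C/CC/C(C(=O)OC)=C/[O-].[Li+] | intermediate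
17 | (2Z,6Z)-enol triflate of the bis-silylated chain | CC(C)(C)[Si](C)(C)OCC/C(C)=C/C=C(/C(C)C)C[C@@H](O[Si](C)(C)C(C)(C)C)/C(C(=O)OC)=C/CC/C(C(=O)OC)=C/OS(=O)(=O)C(F)(F)F | intermediate
18 | C3 primary alcohol enol triflate | OCC/C(C)=C/C=C(/C(C)C)C[C@@H](O[Si](C)(C)C(C)(C)C)/C(C(=O)OC)=C/CC/C(C(=O)OC)=C/OS(=O)(=O)C(F)(F)F | intermediate
19 | C3 aldehyde enol triflate (seco compound) | O=CC/C(C)=C/C=C(/C(C)C)C[C@@H](O[Si](C)(C)C(C)(C)C)/C(C(=O)OC)=C/CC/C(C(=O)OC)=C/OS(=O)(=O)C(F)(F)F | intermediate
20 | macrocycle, (3R)-triethylsilyl ether, (10R)-tert-butyldimethylsilyl ether | COC(=O)/C1=C\[C@H](O[Si](CC)(CC)CC)C/C(C)=C/C=C(/C(C)C)C[C@@H](O[Si](C)(C)C(C)(C)C)/C(C(=O)OC)=C/CC1 | intermediate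
21 | macrocycle, (3R)-acetate, (10R)-tert-butyldimethylsilyl ether | COC(=O)/C1=C\[C@H](OC(C)=O)C/C(C)=C/C=C(/C(C)C)C[C@@H](O[Si](C)(C)C(C)(C)C)/C(C(=O)OC)=C/CC1 | intermediate
22 | dimethyl (1Z,3R,5E,7E,10R,11Z)-3-acetoxy-10-hydroxy-5-methyl-8-(propan-2-yl)cyclotetradeca-1,5,7,11-tetraene-1,11-dicarboxylate | COC(=O)/C1=C\[C@H](OC(C)=O)C/C(C)=C/C=C(/C(C)C)C[C@@H](O)/C(C(=O)OC)=C/CC1 | target

Total step count: 14. Longest linear sequence: 13 steps (steps 2 to 14, from 3-methylbut-1-yne). Step 1 is a one-step side branch.

Steps most likely to fail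

Step 12.
- **What may go wrong:** Oligomerisation may compete with ring closure. TESCl may turn the easily enolised β,γ-unsaturated aldehyde into a silyl dienol ether. Lactonisation of the chromium alkoxide may outrun its silylation. The ligand may fail to override the conformational bias of the forming ring.
- **Fallback:** It reverses the polarity at C3, sets out from 19 and comes back at 21. Acetyl bromide with catalytic ZnBr2 in CH2Cl2 at −20 °C adds across the aldehyde of 19 to give the 1-bromoalkyl acetate F1 as both C3 epimers. A nickel-catalysed enantioconvergent reductive cross-electrophile coupling (NiBr2(dme), chiral bis(oxazoline), Mn, DMA, slow addition) then joins the α-acetoxyalkyl carbon C3 to the alkenyl triflate carbon C2. This gives 21 directly, with the acetate in place before the C–C bond forms, so steps 12 and 13 are both replaced.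

Step 9.
- **What may go wrong:** γ-Deprotonation of the C11 enoate or conjugate addition of the amide base may compete with enolisation at C1. The alkoxide released in the formylation may attack the fresh enol triflate. The Z-selectivity may erode.
- **Fallback:** It gives up the strong-base enolate, sets out from 15 and comes back at 17. A titanium-mediated crossed Claisen condensation (TiCl4, Bu3N, HCO2Me, CH2Cl2, 0 °C) enolises only the ester that has α-hydrogens and gives the isolated α-formyl ester F2. This far more acidic compound is then deprotonated on its own with LiN(SiMe3)2 (1 equiv, THF, −78 °C). The chelated enolate is sulfonylated with PhNTf2 in the absence of any alkoxide to give 17.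

Step 5.
- **What may go wrong:** The acidic medium may shift the double bond of the β,γ-unsaturated aldehyde. An uncatalysed background addition may lower the enantiomeric purity. The catalyst may differentiate the faces of this aliphatic aldehyde poorly.
- **Fallback:** It sets C10 by reduction instead of by C–C bond formation, sets out from 8 and comes back at 10. The MgI2-promoted iodo-aldol reaction of 8 with methyl propiolate (CH2Cl2, 0 °C) gives the racemic β-iodo hydroxy ester F3. Dess–Martin oxidation gives the α-(iodomethylidene) β-keto ester F4. An oxazaborolidine-catalysed reduction with catecholborane (Corey–Bakshi–Shibata reduction, toluene, −78 °C) then delivers (R)-configured 10.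

Further compounds
F1 | step 12 | 1-bromoalkyl acetate derived from 19 (both C3 epimers) | CC(=O)OC(Br)C/C(C)=C/C=C(/C(C)C)C[C@@H](O[Si](C)(C)C(C)(C)C)/C(C(=O)OC)=C/CC/C(C(=O)OC)=C/OS(=O)(=O)C(F)(F)F
F2 | step 9 | α-formyl ester derived from 15 (C1 epimers, in equilibrium with the enol) | CC(C)(C)[Si](C)(C)OCC/C(C)=C/C=C(/C(C)C)C[C@@H](O[Si](C)(C)C(C)(C)C)/C(C(=O)OC)=C/CCC(C=O)C(=O)OC
F3 | step 5 | racemic β-iodo hydroxy ester (racemate of 10) | CC(C)/C(CC(O)/C(C(=O)OC)=C/I)=C/B1OC(C)(C)C(C)(C)O1
F4 | step 5 | α-(iodomethylidene) β-keto ester (C10 ketone) | CC(C)/C(CC(=O)/C(C(=O)OC)=C/I)=C/B1OC(C)(C)C(C)(C)O1
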